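**Retrosynthetic overview** (azulene numbering of the target: C1–C3, C3a, C4–C8, C8a)
1. Target 9 ⇒ diol 8 by acylation of the secondary allylic hydroxyl at C4; 8 ⇒ hydroxy ketone 7 by addition of an isopropyl nucleophile to the C3 ketone.
2. Enabling feature: the carbinol carbon C3 of the five-membered ring is a latent ketone whose α-carbon (C3a) and β-carbon (C8a, carrying the angular methyl) are the two ring-fusion atoms. Both bonds that tie the five-membered ring to the seven-membered ring (C8a–C8 and C3a–C4) are therefore the bonds of a conjugate addition/aldol on 3-methylcyclopent-2-en-1-one.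
3. 7 ⇒ diene 6 by ring-closing metathesis at C5=C6; 6 ⇒ enone 1 + homoallyl Grignard 4 (from bromide 2) + acrolein 3 in one three-component operation (C8a set by the catalyst, C3a and C4 relayed from it).
4. Ring order: the five-membered ring is bought (1); the seven-membered ring is closed second (step 2).

Key step: step 1

Assumption: the sense of induction of the copper–carbene catalyst is not asserted here; the ligand antipode that gives the (S)-configured quaternary carbon is to be fixed in a trial run.

**Step 1**
Reactants: 1 3-methylcyclopent-2-en-1-one; 2 4-bromo-2-methylbut-1-ene; 3 prop-2-enal (acrolein)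
Product: 6 (2S,3S)-2-[(1S)-1-hydroxyprop-2-en-1-yl]-3-methyl-3-(3-methylbut-3-en-1-yl)cyclopentan-1-one, via Grignard reagent 4 (not isolated), via magnesium enolate 5 (not isolated)
Conditions: 2, Mg, Et2O, reflux (gives 4, 1.1 equiv); Cu(OTf)2 (3 mol%), 1-mesityl-3-[(2R)-1-hydroxy-3,3-dimethylbutan-2-yl]-4,5-dihydroimidazolium hexafluorophosphate or its antipode (4 mol%), Et2O, −30 °C, slow addition of 1; then 3 (freshly distilled, 1.5 equiv), −78 °C; AcOH in THF, −78 °C
Reagents that add atoms: none
Why: A copper–N-heterocyclic carbene complex formed in situ transfers the homoallyl group of 4 to the β-carbon of 1, and the regiodefined magnesium enolate 5 then adds to the carbonyl of 3, so the C8a–C8 and C3a–C4 bonds are made in one flask. The closest known reaction type is the copper-catalysed asymmetric conjugate addition of Grignard reagents to β-methyl cycloalkenones (all-carbon quaternary centres) with aldol trapping of the magnesium enolate. No ring is closed here; the step puts on the bought five-membered ring the two arms that step 2 joins. The quaternary centre is set by the chiral ligand; the α-centre is set by approach of the aldehyde to the enolate face anti to the larger homoallyl arm (syn to methyl), which is the trans relation that becomes the trans ring fusion; the carbinol centre follows from a Zimmerman–Traxler chair of the ring-locked enolate with the vinyl group equatorial (anti aldol). The step needs 1,4- over 1,2-addition to 1 (copper catalysis in Et2O), 1,2-attack on acrolein without enolate equilibration (magnesium enolate at −78 °C, aldehyde without α-hydrogens) and a cold acetic acid quench against retro-aldol and dehydration. The facial selectivity rests on a modest steric difference between methyl and the homoallyl arm and is treated under the risks.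

**Step 2**
Reactants: 6 (2S,3S)-2-[(1S)-1-hydroxyprop-2-en-1-yl]-3-methyl-3-(3-methylbut-3-en-1-yl)cyclopentan-1-one
Product: 7 (3aS,4S,8aS)-4-hydroxy-6,8a-dimethyl-2,3a,4,7,8,8a-hexahydroazulen-3(1H)-one
Conditions: second-generation Grubbs catalyst (H2IMes)(PCy3)Cl2Ru=CHPh (5 mol%), CH2Cl2 (0.005 M), 40 °C
Reagents that add atoms: none
Why: Ring-closing olefin metathesis: the ruthenium carbene loads on the unhindered vinyl carbinol and closes onto the 1,1-disubstituted alkene held on the neighbouring ring carbon, so the trisubstituted C5=C6 alkene of the seven-membered ring forms with loss of ethene, no stereocentre is touched and the trans arrangement of the two arms becomes the trans ring fusion.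

**Step 3**
Reactants: 7 (3aS,4S,8aS)-4-hydroxy-6,8a-dimethyl-2,3a,4,7,8,8a-hexahydroazulen-3(1H)-one
Product: 8 (3R,3aS,4S,8aS)-6,8a-dimethyl-3-(propan-2-yl)-1,2,3,3a,4,7,8,8a-octahydroazulene-3,4-diol
Conditions: iPrMgCl (4 equiv), anhydrous CeCl3 (4 equiv), THF, −78 → −20 °C; 10% aq. AcOH
Reagents that add atoms: isopropylmagnesium chloride, CC(C)[Mg]Cl
Why: Organocerium (Imamoto) 1,2-addition: after one equivalent has deprotonated the hydroxyl, the weakly basic isopropylcerium reagent adds to the hindered ketone without enolisation, β-hydride reduction or retro-aldol opening, and it should enter from the face opposite the pseudoaxial angular methyl and the C3a–C4 bond (the face of H-3a), which places the new hydroxyl cis to the angular methyl and sets (3R).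

**Step 4**
Reactants: 8 (3R,3aS,4S,8aS)-6,8a-dimethyl-3-(propan-2-yl)-1,2,3,3a,4,7,8,8a-octahydroazulene-3,4-diol
Product: 9 (3R,3aS,4S,8aS)-3-hydroxy-6,8a-dimethyl-3-(propan-2-yl)-1,2,3,3a,4,7,8,8a-octahydroazulen-4-yl 4-methoxybenzoate
Conditions: 4-methoxybenzoyl chloride (1.5 equiv), Et3N, DMAP (0.2 equiv), CH2Cl2, 0 °C → rt
Reagents that add atoms: 4-methoxybenzoyl chloride, COc1ccc(cc1)C(Cl)=O
Why: DMAP-catalysed acylation with an acid chloride: the secondary allylic hydroxyl at C4 is esterified with retention while the tertiary hydroxyl at C3 is too hindered to react.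

**Compound list**
1 | 3-methylcyclopent-2-en-1-one | CC1=CC(=O)CC1 | starting material
2 | 4-bromo-2-methylbut-1-ene | CC(=C)CCBr | starting material
3 | prop-2-enal (acrolein) | C=CC=O | starting material
4 | (3-methylbut-3-en-1-yl)magnesium bromide | CC(=C)CC[Mg]Br | intermediate
5 | bromomagnesium (3S)-3-methyl-3-(3-methylbut-3-en-1-yl)cyclopent-1-en-1-olate | Br[Mg]OC1=C[C@@](C)(CCC(C)=C)CC1 | intermediate
6 | (2S,3S)-2-[(1S)-1-hydroxyprop-2-en-1-yl]-3-methyl-3-(3-methylbut-3-en-1-yl)cyclopentan-1-one (hydroxyallyl arm trans to the homoallyl arm, cis to methyl) | O[C@@H](C=C)[C@H]1C(=O)CC[C@]1(C)CCC(C)=C | intermediate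
7 | (3aS,4S,8aS)-4-hydroxy-6,8a-dimethyl-2,3a,4,7,8,8a-hexahydroazulen-3(1H)-one (trans-fused; 4-OH cis to H-3a) | O[C@H]1C=C(C)CC[C@@]2(C)CCC(=O)[C@H]12 | intermediate
8 | (3R,3aS,4S,8aS)-6,8a-dimethyl-3-(propan-2-yl)-1,2,3,3a,4,7,8,8a-octahydroazulene-3,4-diol (3-OH cis to the angular methyl) | O[C@H]1C=C(C)CC[C@@]2(C)CC[C@@](O)(C(C)C)[C@H]12 | intermediate
9 | (3R,3aS,4S,8aS)-3-hydroxy-6,8a-dimethyl-3-(propan-2-yl)-1,2,3,3a,4,7,8,8a-octahydroazulen-4-yl 4-methoxybenzoate | COc1ccc(C(=O)O[C@H]2C=C(C)CC[C@@]3(C)CC[C@@](O)(C(C)C)[C@H]23)cc1 | target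

Total step count: 4. Longest linear sequence: 4 steps.

**Steps most likely to fail**

1. Step 1. The aldehyde may not distinguish well enough between the methyl and homoallyl faces of enolate 5, and the syn/anti ratio at the carbinol or the enantioselectivity of the conjugate addition may be low. The fallback sets out from 1 and 4 and comes back at 6; it replaces substrate control by catalyst control in the aldol. The conjugate addition is run as above, but enolate 5 is silylated with Me3SiCl/Et3N to give (S)-trimethyl{[3-methyl-3-(3-methylbut-3-en-1-yl)cyclopent-1-en-1-yl]oxy}silane F1, which can be purified. SiCl4 with catalytic Hg(OAc)2 converts it into the trichlorosilyl enolate (S)-trichloro{[3-methyl-3-(3-methylbut-3-en-1-yl)cyclopent-1-en-1-yl]oxy}silane F2. A chiral phosphoramide-catalysed (Lewis-base-catalysed) aldol addition of F2 to 3 in CH2Cl2 at −78 °C is a known anti-selective reaction of ring-locked trichlorosilyl enolates in which the catalyst fixes the enolate face. It gives the trichlorosilyl ether of 6, F3, which aqueous NaHCO3 hydrolyses to 6.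

2. Step 3. Enolisation, hydride transfer from the isopropyl reagent or retro-aldol opening may compete with addition to the hindered ketone. The fallback sets out from 7 and comes back at 8. The smaller, non-reducing isopropenylmagnesium bromide with CeCl3 in THF at −78 °C adds to the ketone to give (3S,3aS,4S,8aS)-6,8a-dimethyl-3-(prop-1-en-2-yl)-1,2,3,3a,4,7,8,8a-octahydroazulene-3,4-diol F4. Hydrogenation with RhCl(PPh3)3 under H2 in benzene then saturates the 1,1-disubstituted alkene in preference to the trisubstituted ring alkene and gives 8.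

3. Step 2. Closure to the trisubstituted alkene may be slow, so that oligomerisation or ruthenium-hydride isomerisation of the allylic alcohol to a ketone takes over. The fallback sets out from 6 and comes back at 8; it changes the order of ring closure and carbonyl addition. iPrMgCl/CeCl3 is added to 6 first to give (1R,2S,3S)-2-[(1S)-1-hydroxyprop-2-en-1-yl]-3-methyl-3-(3-methylbut-3-en-1-yl)-1-(propan-2-yl)cyclopentan-1-ol F5. This diene has no ketone, and the fully substituted carbinol next to the arms should favour cyclisation. Ring-closing metathesis with the second-generation Grubbs catalyst then gives 8 directly.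

**Further compounds**
F1 | step 1 | (S)-trimethyl{[3-methyl-3-(3-methylbut-3-en-1-yl)cyclopent-1-en-1-yl]oxy}silane | C[Si](C)(C)OC1=C[C@@](C)(CCC(C)=C)CC1
F2 | step 1 | (S)-trichloro{[3-methyl-3-(3-methylbut-3-en-1-yl)cyclopent-1-en-1-yl]oxy}silane | Cl[Si](Cl)(Cl)OC1=C[C@@](C)(CCC(C)=C)CC1
F3 | step 1 | trichlorosilyl ether of 6, (2S,3S)-3-methyl-3-(3-methylbut-3-en-1-yl)-2-[(1S)-1-(trichlorosilyloxy)prop-2-en-1-yl]cyclopentan-1-one | Cl[Si](Cl)(Cl)O[C@@H](C=C)[C@H]1C(=O)CC[C@]1(C)CCC(C)=C
F4 | step 3 | (3S,3aS,4S,8aS)-6,8a-dimethyl-3-(prop-1-en-2-yl)-1,2,3,3a,4,7,8,8a-octahydroazulene-3,4-diol | O[C@H]1C=C(C)CC[C@@]2(C)CC[C@@](O)(C(C)=C)[C@H]12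
F5 | step 2 | (1R,2S,3S)-2-[(1S)-1-hydroxyprop-2-en-1-yl]-3-methyl-3-(3-methylbut-3-en-1-yl)-1-(propan-2-yl)cyclopentan-1-ol | O[C@@H](C=C)[C@H]1[C@](O)(C(C)C)CC[C@]1(C)CCC(C)=C
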